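Remark on the chemistry: the target SMILES has no stereocentre and no configured double bond, so arthonioic acid is achiral. The "single enantiomer" is the compound itself and no step has to control configuration.

Atom labels used throughout: each half is numbered as a polyketide chain. C1 is the carboxyl carbon, C2–C7 are the ring carbons (C2 bears C1, C3 and C5 bear oxygen, C7 bears the side chain), C8 is the benzylic CH2, C9 the ketone carbon and C10–C14 the pentyl group. Prefix A is the acyl half (ring A) and prefix B the half with the free acid (ring B). The depside bond is A-C1(=O)–O–B-C5, and the methyl ether sits on the oxygen at B-C3.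

## The problem

Arthonioic acid (16) is a depside of two benzene rings. Ring A is a 2,4-dihydroxy-6-(2-oxoheptyl)benzoyl group, and it is esterified to the oxygen at B-C5 of a 2-methoxy-6-(2-oxoheptyl)benzoic acid. A synthesis has to solve four things.

- **Ketone next to carboxyl.** In both halves an enolisable C9 ketone sits five atoms from the C1 carboxyl carbon. Whenever C1 is activated or carries a good leaving group, the enol oxygen closes onto it and a 3-pentylisocoumarin results. The aryl ester at A-C1 is such a leaving-group ester.
- **Hindered ester.** The depside bond joins a di-ortho-substituted benzoic acid to an electron-poor phenol.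
- **Five oxygen functions to tell apart.** B-C3–O must be methylated although it is the hydrogen-bonded, less reactive phenol of ring B. B-C5–O must be acylated. B-C1 must end as the free acid, and the two phenols of ring A must end free.
- **Fragile groups.** The aryl ester will not survive hydroxide, alkoxide or amines at elevated temperature, and the keto acid will not survive strong acid or dehydrating agents. The endgame is therefore limited to mild aqueous acid and neutral hydrogenolysis.

The feature that opens the problem is the oxygen pattern. In each half C1, C3, C5 and C9 carry oxygen on every second carbon of an unbranched C14 chain, and the ring bond C2–C7 is the aldol bond of a 3,5,7,9-tetraoxotetradecanoate. The depside carbonyl A-C1 is therefore the terminus of a poly-β-carbonyl chain. It can be offered to B-C5–OH as an acylketene carbon before ring A (A-C2 to A-C7) exists. Both halves can come from one and the same chain, a diketo-dioxinone, used in two modes. For ring B the dioxinone ring is kept, so that its acetonide ties up B-C1 and B-C3–O and leaves B-C5–OH as the only free hydroxyl. For ring A the dioxinone ring is opened thermally to the acylketene.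

## Retrosynthesis

16 is traced back to benzyl ester 15 and then to bis-dioxolane 14. Only the O–CH2Ph bond of the ester and the four C–O bonds of two ketals are cut. Hydrogenolysis is the one neutral way to free B-C1 next to an aryl ester. Masking both C9 ketones until after the depside bond is made keeps the isocoumarin closure out of every earlier step. The forward reactions must spare the depside: dilute aqueous acid, then H2 over Pd/C.

14 is cut at two bonds at once: the ester bond A-C1–O(B-C5) and the ring bond A-C2–A-C7. This gives phenol 11 and diketo-dioxinone 6. A cut of the ester bond alone would leave a hindered, protected keto acid to be activated. The double cut removes the whole of ring A and leaves an acyclic precursor with no phenol to protect. The forward reaction must generate acylketene 12 from 6 and let the one free hydroxyl of 11 capture it to give aryl trioxo ester 13. Ring A must then close by the A-C2 to A-C7 aldol without loss of the aryloxide. The A-C9 carbonyl is kept as a dioxolane because a free ketone there would open further aldol and pyranone modes.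

11 is traced back to allyl ether 10, then through chelated phenol 9 to allyloxy-benzodioxinone 8, and on to hydroxy-benzodioxinone 7. The cuts are the O–allyl bond at B-C5, the O–CH3 bond at B-C3 and the B-C1–O(benzyl) bond. In 7 the acetonide joins B-C1 and B-C3–O, so B-C5–OH is the only free hydroxyl and takes the temporary allyl group without any question of selectivity. Benzyl alkoxide then opens the lactone. That places the benzyl ester on B-C1, expels acetone and frees only the B-C3 phenoxide, which is methylated in the same flask. Pd(0) removes the allyl group without touching the benzyl ester or the ketal.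

7 is cut at the ring bond B-C2–B-C7 only, back to the same diketo-dioxinone 6. Ring B is made by the known base-mediated aromatisation of a diketo-dioxinone with the dioxinone ring retained. No acid is needed, so the dioxolane is safe, and the acylketene is generated only once in the whole route, in the key step. Using 6 twice halves the preparative work before the key step.

6 is cut at the C6–C7 bond into keto-dioxinone 5 (C1–C6) and Weinreb amide 3 (C7–C14). This cut sits between two carbonyl groups and corresponds to a Claisen-type acylation of the terminal carbanion of the dianion of 5. The Weinreb amide stops the addition at the ketone stage.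

3 comes from ketal ester 2 by ester-to-amide exchange, and 2 from commercial ethyl 3-oxooctanoate 1 by ketalisation. 5 comes from commercial 2,2,6-trimethyl-4H-1,3-dioxin-4-one 4 by acylation of its dienolate at the methyl carbon.

## Roads not taken

Alternative 1: the obvious cut is the depside C–O bond alone. The halves would be 2,4-bis(benzyloxy)-6-(2-oxoheptyl)benzoic acid A1 and benzyl 4-hydroxy-2-methoxy-6-(2-oxoheptyl)benzoate A2. Each would be made from an orsellinate ester by lateral lithiation and acylation with a hexanoyl donor. The forward key step is a carbodiimide or mixed-anhydride esterification. The activated form of A1 carries its own nucleophile: the enol oxygen at A-C9 should close to 6,8-bis(benzyloxy)-3-pentyl-1H-isochromen-1-one A3 faster than a hindered acyl carbon meets an electron-poor phenol. Both ketones would therefore need masks anyway. Ring A would need two benzyl ethers and an ester hydrolysis, and each ring would be elaborated separately. The chosen plan delivers A-C1 as a neutral ketene with no leaving group, needs no protection on ring A and builds both rings from one precursor.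

Alternative 2: the isocoumarin as an internal active ester. The cut is again the depside bond, but the acyl donor is 6,8-dihydroxy-3-pentyl-1H-isochromen-1-one A4. Ring opening by the phenoxide of A2 would unveil the A-C9 ketone and give 15 directly. The product, however, holds an enol(ate) oxygen six atoms from an aryl ester with a good leaving group, so the reverse reaction is the known base-induced isocoumarin closure. Under the basic conditions needed for the phenoxide, the phenols of A4 are deprotonated and deactivate the lactone carbonyl. The position of the equilibrium cannot be defended. The ketene route is irreversible, since acetone leaves and the ring aromatises.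

Alternative 3: side chains last. Both C8–C9 bonds are cut on a preformed depside of two orsellinate units, benzyl 4-{[2,4-bis(benzyloxy)-6-methylbenzoyl]oxy}-2-methoxy-6-methylbenzoate A5. The forward key step is a twofold lateral deprotonation and acylation with a hexanoyl donor. The aryl ester is the best electrophile in the flask and would be attacked by amide bases and by the benzylic anions. The two methyl groups differ in acidity, and the product ketones are more acidic than the starting methyl groups. The chosen plan forms both C8–C9 relationships before any ester sensitive to base exists.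

Key step: step 9

## Route

Step 1
Reactants: 1 ethyl 3-oxooctanoate
Product: 2 ethyl 2-(2-pentyl-1,3-dioxolan-2-yl)acetate
Conditions: ethylene glycol, TsOH·H2O (cat.), PhMe, reflux, Dean–Stark
Reagents that add atoms: ethylene glycol OCCO
Why: Acid-catalysed ketalisation of the ketone of a β-keto ester with azeotropic removal of water; the cyclic ketal is chosen because it resists β-elimination to an enol ether.

Step 2
Reactants: 2 ethyl 2-(2-pentyl-1,3-dioxolan-2-yl)acetate
Product: 3 N-methoxy-N-methyl-2-(2-pentyl-1,3-dioxolan-2-yl)acetamide
Conditions: MeNH(OMe)·HCl, iPrMgCl, THF, −20 → 0 °C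
Reagents that add atoms: N,O-dimethylhydroxylamine hydrochloride CNOC.Cl
Why: Direct ester-to-Weinreb-amide exchange with the magnesium amide, which works on enolisable esters; the ketal is inert to the basic medium.

Step 3
Reactants: 4 2,2,6-trimethyl-4H-1,3-dioxin-4-one
Product: 5 2,2-dimethyl-6-(2-oxopropyl)-4H-1,3-dioxin-4-one
Conditions: LiHMDS (2 equiv), 4 (2 equiv), THF, −78 °C; AcCl (1 equiv), −78 °C
Reagents that add atoms: acetyl chloride CC(=O)Cl
Why: γ-Acylation of the lithium dienolate of the dioxinone at the exocyclic carbon; the second equivalent of enolate takes up the proton of the more acidic product.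

Step 4
Reactants: 5 2,2-dimethyl-6-(2-oxopropyl)-4H-1,3-dioxin-4-one; 3 N-methoxy-N-methyl-2-(2-pentyl-1,3-dioxolan-2-yl)acetamide
Product: 6 2,2-dimethyl-6-[2,4-dioxo-5-(2-pentyl-1,3-dioxolan-2-yl)pentyl]-4H-1,3-dioxin-4-one
Conditions: LDA (2.2 equiv), THF, −78 → −40 °C; then 3, −78 → −20 °C; aq. NH4Cl
Reagents that add atoms: none
Why: Claisen-type acylation of the terminal (methyl-derived) carbanion of the dianion of 5 by a Weinreb amide; the chelated tetrahedral intermediate prevents over-addition and releases the 1,3-diketone on work-up.

Step 5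
Reactants: 6 2,2-dimethyl-6-[2,4-dioxo-5-(2-pentyl-1,3-dioxolan-2-yl)pentyl]-4H-1,3-dioxin-4-one
Product: 7 7-hydroxy-2,2-dimethyl-5-[(2-pentyl-1,3-dioxolan-2-yl)methyl]-4H-1,3-benzodioxin-4-one
Conditions: Et3N (excess), CH2Cl2, rt
Reagents that add atoms: none
Why: Known base-mediated aromatisation of a diketo-dioxinone to an acetonide-protected β-resorcylate: intramolecular aldol addition of the dioxinone α-carbon (B-C2) to the B-C7 ketone, then loss of water. The dioxinone ring stays intact, so no ketene is formed, and no acid is used, so the dioxolane is not at risk.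

Step 6
Reactants: 7 7-hydroxy-2,2-dimethyl-5-[(2-pentyl-1,3-dioxolan-2-yl)methyl]-4H-1,3-benzodioxin-4-one
Product: 8 7-(allyloxy)-2,2-dimethyl-5-[(2-pentyl-1,3-dioxolan-2-yl)methyl]-4H-1,3-benzodioxin-4-one
Conditions: allyl bromide, K2CO3, DMF, rt
Reagents that add atoms: allyl bromide C=CCBr
Why: Williamson etherification of the only free hydroxyl (B-C5–OH); the B-C3 oxygen and the carboxyl are locked in the acetonide, so no selectivity between phenols is asked for.

Step 7
Reactants: 8 7-(allyloxy)-2,2-dimethyl-5-[(2-pentyl-1,3-dioxolan-2-yl)methyl]-4H-1,3-benzodioxin-4-one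
Product: 10 benzyl 4-(allyloxy)-2-methoxy-6-[(2-pentyl-1,3-dioxolan-2-yl)methyl]benzoate, via chelated phenol 9 (not isolated)
Conditions: BnOH (1.5 equiv), Cs2CO3 (2 equiv), DMF, 50 °C; then MeI (excess), rt
Reagents that add atoms: benzyl alcohol OCc1ccccc1; methyl iodide CI
Why: Known alkoxide opening of a benzodioxinone: benzyl alkoxide adds to the lactone carbonyl, the hemiketal oxide collapses to acetone and the B-C3 phenoxide of 9, and this phenoxide is O-methylated in the same flask (Williamson). Etherification of B-C5–O beforehand keeps the lactone carbonyl electrophilic, since no ring phenoxide can form.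

Step 8
Reactants: 10 benzyl 4-(allyloxy)-2-methoxy-6-[(2-pentyl-1,3-dioxolan-2-yl)methyl]benzoate
Product: 11 benzyl 4-hydroxy-2-methoxy-6-[(2-pentyl-1,3-dioxolan-2-yl)methyl]benzoate
Conditions: Pd(PPh3)4 (5 mol %), morpholine, THF, rt
Reagents that add atoms: none
Why: Pd(0)-catalysed deallylation of an aryl allyl ether via a π-allyl complex that morpholine intercepts; benzyl ester, methyl ether and ketal do not ionise under these conditions.

Step 9
Reactants: 11 benzyl 4-hydroxy-2-methoxy-6-[(2-pentyl-1,3-dioxolan-2-yl)methyl]benzoate; 6 2,2-dimethyl-6-[2,4-dioxo-5-(2-pentyl-1,3-dioxolan-2-yl)pentyl]-4H-1,3-dioxin-4-one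
Product: 14 benzyl 4-({2,4-dihydroxy-6-[(2-pentyl-1,3-dioxolan-2-yl)methyl]benzoyl}oxy)-2-methoxy-6-[(2-pentyl-1,3-dioxolan-2-yl)methyl]benzoate, via acylketene 12 (not isolated), via aryl trioxo ester 13 (not isolated)
Conditions: 6 (1.5 equiv, slow addition to 11 at about 0.3 M), PhMe, 110 °C; cool to 0 °C, Et3N (0.3 equiv), 0 °C → rt; then AcOH
Reagents that add atoms: none
Why: Proposed new method: heating 6 without base should cause retro-hetero-Diels–Alder loss of acetone to acylketene 12, which the only free hydroxyl of 11 (B-C5–OH) should capture at the ketene carbon to give aryl 3,5,7-trioxo ester 13; amine-catalysed intramolecular aldol addition of A-C2 to the A-C7 ketone and loss of water should then give the aromatic ring A of 14. The closest known reaction type is the thermolysis of diketo-dioxinones with aliphatic alcohols followed by aldol aromatisation to alkyl β-resorcylates, together with the capture of acylketenes from simple dioxinones by phenols to give aryl acetoacetates; new here is that the ketene acceptor is a phenol and that the resulting aryl ester must survive the aromatisation. Ring A closes in a 6-(enolendo)-exo-trig aldol mode between A-C2 and A-C7, and dehydration of the carbinol with enolisation of the A-C3 and A-C5 carbonyls makes the closure irreversible. No stereocentre remains, because the carbinol centre at A-C7 is lost on aromatisation. The step needs O-acylation of a single phenol, which the neutral thermal conditions and the one free hydroxyl of 11 secure, and it needs the aldol closure to outrun expulsion of the aryloxide by the A-C5 enol oxygen (2-pyranone closure) or by A-C6 (Claisen closure). Three features of 13 favour the aldol: A-C2–H is the most acidic methylene once the ester is an aryl ester, the A-C9 carbonyl is masked as a dioxolane so that A-C7 is the only ketone within six-membered reach of an acidic carbon, and a weak amine base at low temperature keeps the concentration of free enolate oxygen small. Once ring A is formed, its 2-OH hydrogen-bonds to the depside carbonyl and lowers its electrophilicity.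

Step 10
Reactants: 14 benzyl 4-({2,4-dihydroxy-6-[(2-pentyl-1,3-dioxolan-2-yl)methyl]benzoyl}oxy)-2-methoxy-6-[(2-pentyl-1,3-dioxolan-2-yl)methyl]benzoate
Product: 15 benzyl 4-{[2,4-dihydroxy-6-(2-oxoheptyl)benzoyl]oxy}-2-methoxy-6-(2-oxoheptyl)benzoate
Conditions: 1 M aq. HCl–THF (1:4), rt
Reagents that add atoms: water O
Why: Acid-catalysed hydrolysis of two dialkyl-ketone dioxolanes under conditions in which aryl and benzyl esters are stable; B-C1 is still a benzyl ester, so no free keto acid is exposed to acid.

Step 11
Reactants: 15 benzyl 4-{[2,4-dihydroxy-6-(2-oxoheptyl)benzoyl]oxy}-2-methoxy-6-(2-oxoheptyl)benzoate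
Product: 16 arthonioic acid, 4-{[2,4-dihydroxy-6-(2-oxoheptyl)benzoyl]oxy}-2-methoxy-6-(2-oxoheptyl)benzoic acid
Conditions: H2 (1 atm), 10% Pd/C, EtOAc, rt
Reagents that add atoms: none
Why: Neutral hydrogenolysis of the benzyl ester, the classical last step of depside syntheses; the aryl ester and the dialkyl ketones should not be reduced under these conditions.

## Compound list

1 | ethyl 3-oxooctanoate | CCCCCC(=O)CC(=O)OCC | starting material
2 | ethyl 2-(2-pentyl-1,3-dioxolan-2-yl)acetate | CCCCCC1(OCCO1)CC(=O)OCC | intermediate
3 | N-methoxy-N-methyl-2-(2-pentyl-1,3-dioxolan-2-yl)acetamide | CCCCCC1(OCCO1)CC(=O)N(C)OC | intermediate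
4 | 2,2,6-trimethyl-4H-1,3-dioxin-4-one | CC1=CC(=O)OC(C)(C)O1 | starting material
5 | 2,2-dimethyl-6-(2-oxopropyl)-4H-1,3-dioxin-4-one | CC(=O)CC1=CC(=O)OC(C)(C)O1 | intermediate
6 | 2,2-dimethyl-6-[2,4-dioxo-5-(2-pentyl-1,3-dioxolan-2-yl)pentyl]-4H-1,3-dioxin-4-one | CCCCCC1(OCCO1)CC(=O)CC(=O)CC2=CC(=O)OC(C)(C)O2 | intermediate
7 | 7-hydroxy-2,2-dimethyl-5-[(2-pentyl-1,3-dioxolan-2-yl)methyl]-4H-1,3-benzodioxin-4-one | CCCCCC1(OCCO1)Cc2cc(O)cc3OC(C)(C)OC(=O)c23 | intermediate
8 | 7-(allyloxy)-2,2-dimethyl-5-[(2-pentyl-1,3-dioxolan-2-yl)methyl]-4H-1,3-benzodioxin-4-one | CCCCCC1(OCCO1)Cc2cc(OCC=C)cc3OC(C)(C)OC(=O)c23 | intermediate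
9 | benzyl 4-(allyloxy)-2-hydroxy-6-[(2-pentyl-1,3-dioxolan-2-yl)methyl]benzoate | CCCCCC1(OCCO1)Cc2cc(OCC=C)cc(O)c2C(=O)OCc3ccccc3 | intermediate
10 | benzyl 4-(allyloxy)-2-methoxy-6-[(2-pentyl-1,3-dioxolan-2-yl)methyl]benzoate | CCCCCC1(OCCO1)Cc2cc(OCC=C)cc(OC)c2C(=O)OCc3ccccc3 | intermediate
11 | benzyl 4-hydroxy-2-methoxy-6-[(2-pentyl-1,3-dioxolan-2-yl)methyl]benzoate | CCCCCC1(OCCO1)Cc2cc(O)cc(OC)c2C(=O)OCc3ccccc3 | intermediate
12 | 8-(2-pentyl-1,3-dioxolan-2-yl)oct-1-ene-1,3,5,7-tetrone (acylketene) | CCCCCC1(OCCO1)CC(=O)CC(=O)CC(=O)C=C=O | intermediate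
13 | benzyl 2-methoxy-6-[(2-pentyl-1,3-dioxolan-2-yl)methyl]-4-{[3,5,7-trioxo-8-(2-pentyl-1,3-dioxolan-2-yl)octanoyl]oxy}benzoate | CCCCCC1(OCCO1)CC(=O)CC(=O)CC(=O)CC(=O)Oc2cc(CC3(CCCCC)OCCO3)c(C(=O)OCc4ccccc4)c(OC)c2 | intermediate
14 | benzyl 4-({2,4-dihydroxy-6-[(2-pentyl-1,3-dioxolan-2-yl)methyl]benzoyl}oxy)-2-methoxy-6-[(2-pentyl-1,3-dioxolan-2-yl)methyl]benzoate | CCCCCC1(OCCO1)Cc2cc(O)cc(O)c2C(=O)Oc3cc(CC4(CCCCC)OCCO4)c(C(=O)OCc5ccccc5)c(OC)c3 | intermediate
15 | benzyl 4-{[2,4-dihydroxy-6-(2-oxoheptyl)benzoyl]oxy}-2-methoxy-6-(2-oxoheptyl)benzoate | CCCCCC(=O)Cc1cc(O)cc(O)c1C(=O)Oc1cc(CC(=O)CCCCC)c(C(=O)OCc2ccccc2)c(OC)c1 | intermediate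
16 | arthonioic acid | CCCCCC(=O)Cc1cc(O)cc(O)c1C(=O)Oc1cc(CC(=O)CCCCC)c(C(=O)O)c(OC)c1 | target

## Step count and risks

Total step count: 11. Longest linear sequence: 10 steps (1, 2, 4, 5, 6, 7, 8, 9, 10, 11); step 3 is a one-step side branch. Compound 6 enters twice, in step 5 and in step 9.

**Step 9 (key step, proposed new method).** Two processes threaten it. First, capture of the ketene by the electron-poor phenol may be slow, so that the ketene is trapped internally by its own enol oxygen. Second, after capture the aryloxide may be expelled by lactonisation or Claisen closure before the aldol ring closure takes place. The fallback uses only known chemistry, sets out from 7 and 11 and returns to the route at 16. Benzodioxinone 7 is benzylated on its one free phenol (BnBr, K2CO3, DMF) to 7-(benzyloxy)-2,2-dimethyl-5-[(2-pentyl-1,3-dioxolan-2-yl)methyl]-4H-1,3-benzodioxin-4-one F1. Opening with benzyl alcohol and Cs2CO3, followed by BnBr in the same flask in analogy to step 7, gives benzyl 2,4-bis(benzyloxy)-6-[(2-pentyl-1,3-dioxolan-2-yl)methyl]benzoate F2. Saponification (KOH, aq. DMSO, 90 °C) gives 2,4-bis(benzyloxy)-6-[(2-pentyl-1,3-dioxolan-2-yl)methyl]benzoic acid F3, whose C9 carbonyl is still masked and cannot lactonise on activation. Steglich esterification of F3 with phenol 11 (DCC, DMAP, CH2Cl2) gives benzyl 4-({2,4-bis(benzyloxy)-6-[(2-pentyl-1,3-dioxolan-2-yl)methyl]benzoyl}oxy)-2-methoxy-6-[(2-pentyl-1,3-dioxolan-2-yl)methyl]benzoate F4. Ketal hydrolysis as in step 10 gives benzyl 4-{[2,4-bis(benzyloxy)-6-(2-oxoheptyl)benzoyl]oxy}-2-methoxy-6-(2-oxoheptyl)benzoate F5, and hydrogenolysis of all three benzyl groups (H2, Pd/C, EtOAc) gives 16.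

**Step 4.** The dianion of 5 may act as a base on the α-methylene of Weinreb amide 3 instead of adding to it. That would return starting materials or open the dioxolane by β-elimination. The fallback replaces the acylation by an aldol addition and an oxidation. It sets out from 3 and 5 and returns at 6. Amide 3 is reduced (DIBAL-H, THF, −78 °C) to 2-(2-pentyl-1,3-dioxolan-2-yl)acetaldehyde F6. The dianion of 5 adds to F6 at −78 °C, faster than proton transfer, to give racemic 6-[4-hydroxy-2-oxo-5-(2-pentyl-1,3-dioxolan-2-yl)pentyl]-2,2-dimethyl-4H-1,3-dioxin-4-one F7. Dess–Martin oxidation (NaHCO3, CH2Cl2) then gives 6 and removes the transient stereocentre.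

**Step 10.** In aqueous acid the newly freed A-C9 ketone may enol-lactonise onto the aryl ester with loss of the ring B phenol, or the depside may hydrolyse slowly while the second ketal is still being cleaved. The fallback changes the order and the mode of unmasking. It sets out from 14 and returns at 16. Hydrogenolysis (H2, Pd/C, EtOAc) first gives 4-({2,4-dihydroxy-6-[(2-pentyl-1,3-dioxolan-2-yl)methyl]benzoyl}oxy)-2-methoxy-6-[(2-pentyl-1,3-dioxolan-2-yl)methyl]benzoic acid F8. The two ketals are then removed by water-free exchange with acetone (PPTS cat., dry acetone, 40 °C), which transfers the glycol to the solvent and gives 16 at much lower acidity.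

**Step 7.** Addition of benzyl alkoxide to the lactone carbonyl, which is flanked by two ortho substituents and sits on an electron-rich ring, may be slow, so that ring opening stays incomplete and the methylating agent is spent on the alcohol. The fallback opens the ring with the smaller hydroxide and installs the two groups separately. It sets out from 8 and returns at 10. Hydroxide opening (KOH, aq. DMSO, rt → 50 °C; cold acidification) gives 4-(allyloxy)-2-hydroxy-6-[(2-pentyl-1,3-dioxolan-2-yl)methyl]benzoic acid F9. Chemoselective alkylation of the carboxylate (BnBr, KHCO3, DMF, rt) leaves the chelated phenol untouched and gives 9, which is then isolated and methylated (MeI, K2CO3, acetone, reflux) to 10.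

## Further compounds

F1 | step 9 | 7-(benzyloxy)-2,2-dimethyl-5-[(2-pentyl-1,3-dioxolan-2-yl)methyl]-4H-1,3-benzodioxin-4-one | CCCCCC1(OCCO1)Cc2cc(OCc3ccccc3)cc4OC(C)(C)OC(=O)c24
F2 | step 9 | benzyl 2,4-bis(benzyloxy)-6-[(2-pentyl-1,3-dioxolan-2-yl)methyl]benzoate | CCCCCC1(OCCO1)Cc2cc(OCc3ccccc3)cc(OCc4ccccc4)c2C(=O)OCc5ccccc5
F3 | step 9 | 2,4-bis(benzyloxy)-6-[(2-pentyl-1,3-dioxolan-2-yl)methyl]benzoic acid | CCCCCC1(OCCO1)Cc2cc(OCc3ccccc3)cc(OCc4ccccc4)c2C(=O)O
F4 | step 9 | benzyl 4-({2,4-bis(benzyloxy)-6-[(2-pentyl-1,3-dioxolan-2-yl)methyl]benzoyl}oxy)-2-methoxy-6-[(2-pentyl-1,3-dioxolan-2-yl)methyl]benzoate | CCCCCC1(OCCO1)Cc2cc(OCc3ccccc3)cc(OCc4ccccc4)c2C(=O)Oc5cc(CC6(CCCCC)OCCO6)c(C(=O)OCc7ccccc7)c(OC)c5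
F5 | step 9 | benzyl 4-{[2,4-bis(benzyloxy)-6-(2-oxoheptyl)benzoyl]oxy}-2-methoxy-6-(2-oxoheptyl)benzoate | CCCCCC(=O)Cc1cc(OCc2ccccc2)cc(OCc3ccccc3)c1C(=O)Oc4cc(CC(=O)CCCCC)c(C(=O)OCc5ccccc5)c(OC)c4
F6 | step 4 | 2-(2-pentyl-1,3-dioxolan-2-yl)acetaldehyde | CCCCCC1(OCCO1)CC=O
F7 | step 4 | 6-[4-hydroxy-2-oxo-5-(2-pentyl-1,3-dioxolan-2-yl)pentyl]-2,2-dimethyl-4H-1,3-dioxin-4-one (racemic) | CCCCCC1(OCCO1)CC(O)CC(=O)CC2=CC(=O)OC(C)(C)O2
F8 | step 10 | 4-({2,4-dihydroxy-6-[(2-pentyl-1,3-dioxolan-2-yl)methyl]benzoyl}oxy)-2-methoxy-6-[(2-pentyl-1,3-dioxolan-2-yl)methyl]benzoic acid | CCCCCC1(OCCO1)Cc2cc(O)cc(O)c2C(=O)Oc3cc(CC4(CCCCC)OCCO4)c(C(=O)O)c(OC)c3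
F9 | step 7 | 4-(allyloxy)-2-hydroxy-6-[(2-pentyl-1,3-dioxolan-2-yl)methyl]benzoic acid | CCCCCC1(OCCO1)Cc2cc(OCC=C)cc(O)c2C(=O)O
A1 | alternative 1 | 2,4-bis(benzyloxy)-6-(2-oxoheptyl)benzoic acid | CCCCCC(=O)Cc1cc(OCc2ccccc2)cc(OCc3ccccc3)c1C(=O)O
A2 | alternative 1 | benzyl 4-hydroxy-2-methoxy-6-(2-oxoheptyl)benzoate | CCCCCC(=O)Cc1cc(O)cc(OC)c1C(=O)OCc2ccccc2
A3 | alternative 1 | 6,8-bis(benzyloxy)-3-pentyl-1H-isochromen-1-one | CCCCCC1=Cc2cc(OCc3ccccc3)cc(OCc4ccccc4)c2C(=O)O1
A4 | alternative 2 | 6,8-dihydroxy-3-pentyl-1H-isochromen-1-one | CCCCCC1=Cc2cc(O)cc(O)c2C(=O)O1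
A5 | alternative 3 | benzyl 4-{[2,4-bis(benzyloxy)-6-methylbenzoyl]oxy}-2-methoxy-6-methylbenzoate | Cc1cc(OCc2ccccc2)cc(OCc3ccccc3)c1C(=O)Oc4cc(C)c(C(=O)OCc5ccccc5)c(OC)c4
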